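**Strategy.** The route rests on cutting the side chain between C1′, the CH2 on C3 of the quinone ring (ring A), and C2′. In one flask, zirconium-catalysed methylalumination of a terminal C38 alkyne and nickel-catalysed coupling of the resulting (E)-alkenylalane with 2-(chloromethyl)-3-methyl-1,4-naphthoquinone form the C1′–C2′ bond, bring in the C3′ methyl and fix the 2′E olefin; the step exploits the allyl unit C1′–C2′=C3′(CH3) next to ring A. The precursor alkyne carries neither that olefin nor that methyl. It is built from farnesol used twice through one 12-hydroxylated intermediate: as the trienyl tail and, after a triple asymmetric hydrogenation setting C7′, C11′ and C15′, as the saturated block.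

Key step: step 12

Remark: side-chain atoms are numbered C1′ (CH2 on ring A) to C32′. Both antipodes of the iridium catalyst of step 6 are available; the one assumed is the antipode that reduces (2E,6E)-farnesol to (3S,7S)-3,7,11-trimethyldodecan-1-ol, because it adds hydrogen to the olefin face required here. CIP descriptors of the three methyl stereocentres change from compound to compound only because substituent priorities change; the spatial arrangement is the same throughout.

**Route**

Step 1
Reactants: 1 (2E,6E)-farnesol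
Product: 2 tert-butyldimethyl{[(2E,6E)-3,7,11-trimethyldodeca-2,6,10-trien-1-yl]oxy}silane
Conditions: TBSCl, imidazole, CH2Cl2, 0 °C → rt
Reagents that add atoms: tert-butyldimethylsilyl chloride, CC(C)(C)[Si](C)(C)Cl
Why: Standard silylation of a primary allylic alcohol; the silyl ether protects C1 through the next steps and later serves as a latent bromide.

Step 2
Reactants: 2 farnesyl TBS ether
Product: 3 (2E,6E,10E)-12-[(tert-butyldimethylsilyl)oxy]-2,6,10-trimethyldodeca-2,6,10-trien-1-ol
Conditions: SeO2 (0.3 equiv), t-BuOOH (3 equiv), salicylic acid (0.1 equiv), CH2Cl2, 0 °C → rt, stopped before over-oxidation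
Reagents that add atoms: selenium dioxide (catalytic oxygen carrier), O=[Se]=O; tert-butyl hydroperoxide (stoichiometric oxygen source), CC(C)(C)OO
Why: Riley-type allylic oxidation (ene reaction, then [2,3]-sigmatropic shift of the allylseleninic acid) should take place at the (E)-methyl of the terminal, most electron-rich trisubstituted olefin and give the E allylic alcohol, the C2=C3 olefin being deactivated by its allylic oxygen.

Step 3
Reactants: 3 allylic alcohol
Product: 4 {[(2E,6E,10E)-12-bromo-3,7,11-trimethyldodeca-2,6,10-trien-1-yl]oxy}(tert-butyl)dimethylsilane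
Conditions: CBr4, PPh3, CH2Cl2, −20 → 0 °C
Reagents that add atoms: carbon tetrabromide, BrC(Br)(Br)Br
Why: Appel reaction; the free hydroxyl is activated much faster than the silyl ether and bromide displaces the oxyphosphonium at the primary allylic carbon without allylic transposition.

Step 4
Reactants: 4 allylic bromide
Product: 5 tert-butyldimethyl{[(2E,6E,10E)-3,7,11,15-tetramethylhexadeca-2,6,10-trien-1-yl]oxy}silane
Conditions: isopentylmagnesium bromide (1.5 equiv), Li2CuCl4 (5 mol %), THF, −78 → 0 °C
Reagents that add atoms: isopentylmagnesium bromide, CC(C)CC[Mg]Br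
Why: Copper-catalysed Grignard–allylic bromide cross-coupling (Kochi type) through a dialkylcuprate should substitute at the primary α-carbon with retention of the E olefin, and the allylic silyl ether at the other terminus is inert.

Step 5
Reactants: 5 tail silyl ether
Product: 6 (2E,6E,10E)-1-bromo-3,7,11,15-tetramethylhexadeca-2,6,10-triene
Conditions: Ph3PBr2 (1.2 equiv), CH2Cl2, 0 °C → rt; used crude
Reagents that add atoms: triphenylphosphine dibromide, BrP(Br)(c1ccccc1)(c1ccccc1)c1ccccc1
Why: Direct silyl ether to bromide exchange: the ether oxygen attacks the bromophosphonium salt, the silyl bromide leaves and bromide displaces Ph3PO at the primary allylic carbon, which gives the thermodynamically preferred primary (E)-allylic bromide in one operation.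

Step 6
Reactants: 3 allylic alcohol
Product: 7 (2R,6R,10S)-12-[(tert-butyldimethylsilyl)oxy]-2,6,10-trimethyldodecan-1-ol
Conditions: H2 (50 bar), [Ir(cod)(L)][B(C6H3(CF3)2)4] (1 mol %; L = single enantiomer of 2-phenyl-6,7-dihydro-5H-cyclopenta[b]pyridin-7-yl di-tert-butylphosphinite), CH2Cl2, rt
Reagents that add atoms: none
Why: Iridium-catalysed asymmetric hydrogenation with a chiral P,N ligand; all three olefins have the same local pattern (E, chain(H)C=C(CH3)chain, methyl-bearing carbon on the C12 side of the farnesyl skeleton), so one catalyst antipode should add H2 to the same topological face of each and set C2, C6 and C10 of 7 under catalyst control, as in the known reduction of (2E,6E)-farnesol to one 3,7,11-trimethyldodecanol stereoisomer.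

Step 7
Reactants: 7 saturated alcohol
Product: 8 {[(3S,7R,11R)-12-bromo-3,7,11-trimethyldodecyl]oxy}(tert-butyl)dimethylsilane
Conditions: CBr4, PPh3, CH2Cl2, 0 °C
Reagents that add atoms: carbon tetrabromide, BrC(Br)(Br)Br
Why: Appel reaction at a primary carbon; the adjacent methyl stereocentre is not epimerisable and the silyl ether survives the short, cold reaction.

Step 8
Reactants: 8 saturated bromide; 6 tail allylic bromide
Product: 10 tert-butyl{[(3S,7S,11R,14E,18E,22E)-3,7,11,15,19,23,27-heptamethyloctacosa-14,18,22-trien-1-yl]oxy}dimethylsilane, via alkylmagnesium bromide 9 (not isolated)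
Conditions: 8, Mg turnings, THF, 45 °C; then 6, Li2CuCl4 (5 mol %), THF, −78 → 0 °C
Reagents that add atoms: none
Why: Magnesium insertion into the primary bromide followed by copper-catalysed (Kochi-type) coupling of the β-branched Grignard reagent at the α-carbon of the allylic bromide should form the C16′–C17′ bond with the E olefin and all three stereocentres untouched.

Step 9
Reactants: 10 C35 silyl ether
Product: 11 (6E,10E,14E,18R,22S,26S)-28-bromo-2,6,10,14,18,22,26-heptamethyloctacosa-6,10,14-triene
Conditions: Ph3PBr2 (1.3 equiv), CH2Cl2, 0 °C → rt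
Reagents that add atoms: triphenylphosphine dibromide, BrP(Br)(c1ccccc1)(c1ccccc1)c1ccccc1
Why: The same silyl ether to bromide exchange as in step 5, here at an unhindered primary carbon, with the trisubstituted olefins inert to the phosphonium salt.

Step 10
Reactants: 11 primary bromide
Product: 13 (6S,10R,14R,17E,21E,25E)-6,10,14,18,22,26,30-heptamethylhentriaconta-17,21,25-trien-1-yne, via lithium acetylide 12 (not isolated)
Conditions: propyne, n-BuLi (2 equiv per propyne), TMEDA, THF/hexane, −78 → 0 °C; then 11, −78 °C → rt; H2O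
Reagents that add atoms: propyne (used as 1,3-dilithiopropyne), CC#C
Why: Alkylation of 1,3-dilithiopropyne occurs by SN2 at its more nucleophilic sp3 (propargylic) carbanion, so aqueous quench of acetylide 12 should give the terminal alkyne with the three-carbon unit C2′–C4′ in place.

Step 11
Reactants: 14 menadione (2-methylnaphthalene-1,4-dione)
Product: 15 2-(chloromethyl)-3-methylnaphthalene-1,4-dione
Conditions: 37% aq. HCHO, HCl (g), AcOH, rt, dark
Reagents that add atoms: formaldehyde, C=O; hydrogen chloride, Cl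
Why: Blanc-type chloromethylation at C3, the only free position of the quinone ring.

Step 12
Reactants: 13 C38 alkyne; 15 2-(chloromethyl)-3-methylnaphthalene-1,4-dione
Product: 17 2-methyl-3-[(2E,7S,11R,15R,18E,22E,26E)-3,7,11,15,19,23,27,31-octamethyldotriaconta-2,18,22,26-tetraen-1-yl]naphthalene-1,4-dione, via alkenylalane 16 (not isolated)
Conditions: Me3Al (2 equiv), Cp2ZrCl2 (10 mol %), ClCH2CH2Cl, rt; volatiles removed; then 15, NiCl2(PPh3)2 (3 mol %) reduced with n-BuLi (6 mol %) to zerovalent nickel, THF, −20 °C → rt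
Reagents that add atoms: trimethylaluminium, C[Al](C)C
Why: Cp2ZrCl2 and Me3Al generate a methylzirconocene species that adds methyl and metal syn across the terminal alkyne of 13 with the metal on the terminal carbon, and exchange to aluminium gives the (E)-2-methylalkenylalane 16 (Negishi carboalumination). Zerovalent nickel then inserts into the C–Cl bond of 15, whose CH2 is activated by the quinone ring, the alkenyl group is transferred from aluminium with retention, and reductive elimination forms the C1′–C2′ bond. The closest known reaction type is the nickel-catalysed cross-coupling of alkenylalanes with chloromethylated quinones used for ubiquinone and menaquinone side chains. No ring is closed and no stereocentre is formed; the three methyl stereocentres are remote and untouched. The step needs regioselective methylalumination and retention of the E geometry, secured by the syn, terminal-metal mode of addition to a monosubstituted alkyne, and chemoselectivity, secured because isolated trisubstituted olefins do not undergo carboalumination and excess Me3Al is removed before the quinone is added.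

**Compound list**

1 | (2E,6E)-farnesol, (2E,6E)-3,7,11-trimethyldodeca-2,6,10-trien-1-ol | OC/C=C(\C)CC/C=C(\C)CCC=C(C)C | starting material
2 | tert-butyldimethyl{[(2E,6E)-3,7,11-trimethyldodeca-2,6,10-trien-1-yl]oxy}silane | CC(C)(C)[Si](C)(C)OC/C=C(\C)CC/C=C(\C)CCC=C(C)C | intermediate
3 | (2E,6E,10E)-12-[(tert-butyldimethylsilyl)oxy]-2,6,10-trimethyldodeca-2,6,10-trien-1-ol | CC(C)(C)[Si](C)(C)OC/C=C(\C)CC/C=C(\C)CC/C=C(\C)CO | intermediate
4 | {[(2E,6E,10E)-12-bromo-3,7,11-trimethyldodeca-2,6,10-trien-1-yl]oxy}(tert-butyl)dimethylsilane | CC(C)(C)[Si](C)(C)OC/C=C(\C)CC/C=C(\C)CC/C=C(\C)CBr | intermediate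
5 | tert-butyldimethyl{[(2E,6E,10E)-3,7,11,15-tetramethylhexadeca-2,6,10-trien-1-yl]oxy}silane | CC(C)(C)[Si](C)(C)OC/C=C(\C)CC/C=C(\C)CC/C=C(\C)CCCC(C)C | intermediate
6 | (2E,6E,10E)-1-bromo-3,7,11,15-tetramethylhexadeca-2,6,10-triene | BrC/C=C(\C)CC/C=C(\C)CC/C=C(\C)CCCC(C)C | intermediate
7 | (2R,6R,10S)-12-[(tert-butyldimethylsilyl)oxy]-2,6,10-trimethyldodecan-1-ol | CC(C)(C)[Si](C)(C)OCC[C@@H](C)CCC[C@@H](C)CCC[C@@H](C)CO | intermediate
8 | {[(3S,7R,11R)-12-bromo-3,7,11-trimethyldodecyl]oxy}(tert-butyl)dimethylsilane | CC(C)(C)[Si](C)(C)OCC[C@@H](C)CCC[C@@H](C)CCC[C@@H](C)CBr | intermediate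
9 | {(2R,6R,10S)-12-[(tert-butyldimethylsilyl)oxy]-2,6,10-trimethyldodecyl}magnesium bromide | CC(C)(C)[Si](C)(C)OCC[C@@H](C)CCC[C@@H](C)CCC[C@@H](C)C[Mg]Br | intermediate
10 | tert-butyl{[(3S,7S,11R,14E,18E,22E)-3,7,11,15,19,23,27-heptamethyloctacosa-14,18,22-trien-1-yl]oxy}dimethylsilane | CC(C)(C)[Si](C)(C)OCC[C@@H](C)CCC[C@@H](C)CCC[C@@H](C)CC/C=C(\C)CC/C=C(\C)CC/C=C(\C)CCCC(C)C | intermediate
11 | (6E,10E,14E,18R,22S,26S)-28-bromo-2,6,10,14,18,22,26-heptamethyloctacosa-6,10,14-triene | BrCC[C@@H](C)CCC[C@@H](C)CCC[C@@H](C)CC/C=C(\C)CC/C=C(\C)CC/C=C(\C)CCCC(C)C | intermediate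
12 | [(6S,10R,14R,17E,21E,25E)-6,10,14,18,22,26,30-heptamethylhentriaconta-17,21,25-trien-1-yn-1-yl]lithium | [Li]C#CCCC[C@@H](C)CCC[C@@H](C)CCC[C@@H](C)CC/C=C(\C)CC/C=C(\C)CC/C=C(\C)CCCC(C)C | intermediate
13 | (6S,10R,14R,17E,21E,25E)-6,10,14,18,22,26,30-heptamethylhentriaconta-17,21,25-trien-1-yne | C#CCCC[C@@H](C)CCC[C@@H](C)CCC[C@@H](C)CC/C=C(\C)CC/C=C(\C)CC/C=C(\C)CCCC(C)C | intermediate
14 | menadione, 2-methylnaphthalene-1,4-dione | CC1=CC(=O)c2ccccc2C1=O | starting material
15 | 2-(chloromethyl)-3-methylnaphthalene-1,4-dione | CC1=C(CCl)C(=O)c2ccccc2C1=O | intermediate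
16 | dimethyl[(1E,6S,10R,14R,17E,21E,25E)-2,6,10,14,18,22,26,30-octamethylhentriaconta-1,17,21,25-tetraen-1-yl]alumane | C[Al](C)/C=C(\C)CCC[C@@H](C)CCC[C@@H](C)CCC[C@@H](C)CC/C=C(\C)CC/C=C(\C)CC/C=C(\C)CCCC(C)C | intermediate
17 | 2-methyl-3-[(2E,7S,11R,15R,18E,22E,26E)-3,7,11,15,19,23,27,31-octamethyldotriaconta-2,18,22,26-tetraen-1-yl]naphthalene-1,4-dione | CC1=C(C/C=C(\C)CCC[C@@H](C)CCC[C@@H](C)CCC[C@@H](C)CC/C=C(\C)CC/C=C(\C)CC/C=C(\C)CCCC(C)C)C(=O)c2ccccc2C1=O | target

**Count and risks**

Total step count: 12. Longest linear sequence: 9 steps (steps 1, 2, 3, 4, 5, 8, 9, 10, 12).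

Steps most likely to fail:

1. Step 6. Facial control may be incomplete at one of the three olefins, most plausibly at the 2-methylallylic alcohol terminus, and the resulting diastereomers with remote methyl centres would not be separable; allylic C–O hydrogenolysis could also erode the material. The fallback builds the three stereocentres from the chiral pool instead; it sets out from bromide 6 and comes back at 10.
   - Commercial (R)-2-methylbutane-1,4-diol is silylated at its less hindered C4 hydroxyl (TBSCl, imidazole, CH2Cl2, −20 °C, regioisomer removed by chromatography) to give (R)-4-[(tert-butyldimethylsilyl)oxy]-2-methylbutan-1-ol F1.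
   - Appel bromination gives (R)-(4-bromo-3-methylbutoxy)(tert-butyl)dimethylsilane F2, and magnesium in THF turns it into {(R)-4-[(tert-butyldimethylsilyl)oxy]-2-methylbutyl}magnesium bromide F3.
   - Coupling of F3 with 6 (Li2CuCl4, THF) gives tert-butyldimethyl{[(3S,6E,10E,14E)-3,7,11,15,19-pentamethylicosa-6,10,14-trien-1-yl]oxy}silane F4, and Ph3PBr2 converts it into (6E,10E,14E,18S)-20-bromo-2,6,10,14,18-pentamethylicosa-6,10,14-triene F5.
   - A second coupling with F3 (Li2CuCl4, THF/NMP) gives tert-butyl{[(3S,7R,10E,14E,18E)-3,7,11,15,19,23-hexamethyltetracosa-10,14,18-trien-1-yl]oxy}dimethylsilane F6, and Ph3PBr2 gives (6E,10E,14E,18R,22S)-24-bromo-2,6,10,14,18,22-hexamethyltetracosa-6,10,14-triene F7.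
   - A third coupling of F7 with F3 gives 10. Every methyl stereocentre then comes from the same diol enantiomer.

2. Step 12. The quinone electrophile may be reduced by the alane or by low-valent nickel, or residual Me3Al may transfer methyl, so that the cross-coupling is outrun. The fallback keeps the same bond construction but takes the redox-active quinone out of the organometallic step; it sets out from alkenylalane 16 (made from 13 as in step 12) and comes back at 17. Commercial 1,4-dimethoxy-2-methylnaphthalene is chloromethylated (paraformaldehyde, HCl, AcOH) to 2-(chloromethyl)-1,4-dimethoxy-3-methylnaphthalene F8. Coupling of F8 with 16 under the same nickel catalysis gives 1,4-dimethoxy-2-methyl-3-[(2E,7S,11R,15R,18E,22E,26E)-3,7,11,15,19,23,27,31-octamethyldotriaconta-2,18,22,26-tetraen-1-yl]naphthalene F9. Oxidative demethylation with (NH4)2Ce(NO3)6 in MeCN/H2O at 0 °C then gives 17.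

3. Step 8. The Grignard reagent may attack the γ-carbon of the allylic bromide (SN2′) and give a branched isomer, or homocoupling may consume the allylic partner. The fallback replaces the organocopper coupling by a sulfone alkylation with later reductive desulfonylation; it sets out from 6 and 8 and comes back at 10. Bromide 6 and sodium p-toluenesulfinate in DMF give 1-methyl-4-{[(2E,6E,10E)-3,7,11,15-tetramethylhexadeca-2,6,10-trien-1-yl]sulfonyl}benzene F10. Deprotonation (n-BuLi, THF/HMPA, −78 °C) and alkylation with 8 give tert-butyl{[(3S,7R,11R,14E,18E,22E)-3,7,11,15,19,23,27-heptamethyl-13-(4-methylbenzenesulfonyl)octacosa-14,18,22-trien-1-yl]oxy}dimethylsilane F11 as both C13 epimers. Reductive desulfonylation (PdCl2(dppp), LiBHEt3, THF, 0 °C), which should keep olefin position and geometry, gives 10.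

Further compounds
F1 | step 6 | (R)-4-[(tert-butyldimethylsilyl)oxy]-2-methylbutan-1-ol | CC(C)(C)[Si](C)(C)OCC[C@@H](C)CO
F2 | step 6 | (R)-(4-bromo-3-methylbutoxy)(tert-butyl)dimethylsilane | CC(C)(C)[Si](C)(C)OCC[C@@H](C)CBr
F3 | step 6 | {(R)-4-[(tert-butyldimethylsilyl)oxy]-2-methylbutyl}magnesium bromide | CC(C)(C)[Si](C)(C)OCC[C@@H](C)C[Mg]Br
F4 | step 6 | tert-butyldimethyl{[(3S,6E,10E,14E)-3,7,11,15,19-pentamethylicosa-6,10,14-trien-1-yl]oxy}silane | CC(C)(C)[Si](C)(C)OCC[C@@H](C)CC/C=C(\C)CC/C=C(\C)CC/C=C(\C)CCCC(C)C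
F5 | step 6 | (6E,10E,14E,18S)-20-bromo-2,6,10,14,18-pentamethylicosa-6,10,14-triene | BrCC[C@@H](C)CC/C=C(\C)CC/C=C(\C)CC/C=C(\C)CCCC(C)C
F6 | step 6 | tert-butyl{[(3S,7R,10E,14E,18E)-3,7,11,15,19,23-hexamethyltetracosa-10,14,18-trien-1-yl]oxy}dimethylsilane | CC(C)(C)[Si](C)(C)OCC[C@@H](C)CCC[C@@H](C)CC/C=C(\C)CC/C=C(\C)CC/C=C(\C)CCCC(C)C
F7 | step 6 | (6E,10E,14E,18R,22S)-24-bromo-2,6,10,14,18,22-hexamethyltetracosa-6,10,14-triene | BrCC[C@@H](C)CCC[C@@H](C)CC/C=C(\C)CC/C=C(\C)CC/C=C(\C)CCCC(C)C
F8 | step 12 | 2-(chloromethyl)-1,4-dimethoxy-3-methylnaphthalene | COc1c(C)c(CCl)c(OC)c2ccccc12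
F9 | step 12 | 1,4-dimethoxy-2-methyl-3-[(2E,7S,11R,15R,18E,22E,26E)-3,7,11,15,19,23,27,31-octamethyldotriaconta-2,18,22,26-tetraen-1-yl]naphthalene | COc1c(C)c(C/C=C(\C)CCC[C@@H](C)CCC[C@@H](C)CCC[C@@H](C)CC/C=C(\C)CC/C=C(\C)CC/C=C(\C)CCCC(C)C)c(OC)c2ccccc12
F10 | step 8 | 1-methyl-4-{[(2E,6E,10E)-3,7,11,15-tetramethylhexadeca-2,6,10-trien-1-yl]sulfonyl}benzene | Cc1ccc(cc1)S(=O)(=O)C/C=C(\C)CC/C=C(\C)CC/C=C(\C)CCCC(C)C
F11 | step 8 | tert-butyl{[(3S,7R,11R,14E,18E,22E)-3,7,11,15,19,23,27-heptamethyl-13-(4-methylbenzenesulfonyl)octacosa-14,18,22-trien-1-yl]oxy}dimethylsilane, both C13 epimers | CC(C)(C)[Si](C)(C)OCC[C@@H](C)CCC[C@@H](C)CCC[C@@H](C)CC(/C=C(\C)CC/C=C(\C)CC/C=C(\C)CCCC(C)C)S(=O)(=O)c1ccc(C)cc1
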